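**Retrosynthetic overview**

1. The strategy rests on one feature of the bicyclo[3.2.1]octane core: the carbinol carbon C3 lies between the C2 ring ketone and the side-chain ketone and is bonded to C5, the α-carbon of the bridging C9 ketone. C3–C5 is therefore an aldol bond; cutting it opens the cyclopentane ring C1–C2–C3–C5–C9 to a cyclohexanone (C9, C1, C8, C7, C6, C5) whose quaternary C1 carries a CO–CO–CO–C≡C chain (the Z-alkene is traced back to the alkyne).
2. The tricarbonyl chain is cut back to a C1 acetyl group (aldol with ynal 23, then periodinane oxidation). The acetyl group comes from a C1 ethynyl group, placed on β-diketone 17 by electrophilic alkynylation anti to the C7 prenyl group.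
3. β-Diketone 17 is cut into (S)-3-methyl-4-prenylcyclohexenone 10, prenyl bromide, a methyl nucleophile and isobutyraldehyde. Enone 10 comes from an organocatalytic Michael addition of 5-methylhex-4-enal to methyl vinyl ketone, which sets C7.
4. Ring order: the six-membered ring first (step 3), the five-membered ring last (step 14); desilylation and Lindlar semihydrogenation then finish the side chain.

Key step: step 14

Remark (numbering): C1 = isobutyryl bridgehead, C2 = ring ketone, C3 = carbinol, C5 = prenyl bridgehead, C6–C7–C8 = CH2–CH(prenyl)–CMe2, C9 = bridging ketone (there is no C4); prenyl = 3-methylbut-2-en-1-yl, isobutyryl = 2-methylpropanoyl; monocycles carry cyclohexanone locants (C1 = future C9, C2 = future C1, C3 = future C8, C4 = future C7, C6 = future C5).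

Remark (assumption): the (S)-diphenylprolinol methyl ether is assumed to shield the same enamine face as in its other Michael additions, which gives (S)-6; if the sense were opposite, the (R)-catalyst would be used.

Remark: C6 of the monocycles (future C5) is carried as an epimer mixture; this has no consequence because that centre is enolised in step 14.

**Route**

Step 1
Reactants: 1 2-methylbut-3-en-2-ol; 2 ethyl vinyl ether
Product: 4 5-methylhex-4-enal, via allyl vinyl ether 3 (not isolated)
Conditions: 2 (excess), H3PO4 (cat.), sealed vessel, 150 °C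
Reagents that add atoms: none
Why: Acid-catalysed vinyl transfer gives the tertiary allyl vinyl ether, which undergoes Claisen rearrangement on heating (Saucy–Marbet type) to the γ,δ-unsaturated aldehyde; no stereocentre is formed.

Step 2
Reactants: 4 5-methylhex-4-enal; 5 methyl vinyl ketone
Product: 6 (S)-2-(3-methylbut-2-en-1-yl)-5-oxohexanal
Conditions: (S)-2-(methoxydiphenylmethyl)pyrrolidine (5 mol%), ethyl 3,4-dihydroxybenzoate (20 mol%), neat, 4 °C
Reagents that add atoms: none
Why: Enamine-catalysed asymmetric Michael addition of an aldehyde to an enone; the diphenylmethoxymethyl group blocks one face of the E-enamine, so the enone adds to the other face and the future C7 centre is set as S.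

Step 3
Reactants: 6 (S)-2-(3-methylbut-2-en-1-yl)-5-oxohexanal
Product: 8 (S)-4-(3-methylbut-2-en-1-yl)cyclohex-2-en-1-one, via aldol adduct 7 (not isolated)
Conditions: LiOH (0.5 equiv), i-PrOH, rt
Reagents that add atoms: none
Why: Intramolecular aldol condensation (6-(enolendo)-exo-trig) of the methyl ketone onto the aldehyde, then loss of water to the conjugated enone; the mild base should close the ring faster than the aldehyde α-centre epimerises.

Step 4
Reactants: 8 (S)-4-(3-methylbut-2-en-1-yl)cyclohex-2-en-1-one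
Product: 10 (S)-3-methyl-4-(3-methylbut-2-en-1-yl)cyclohex-2-en-1-one, via lithium enolate 9 (not isolated)
Conditions: Me2CuLi, Et2O, −78 °C; then PhS(Cl)=N-t-Bu, THF, −78 °C → rt
Reagents that add atoms: lithium dimethylcuprate, [Li+].C[Cu-]C
Why: Cuprate 1,4-addition trans to the C4 substituent gives a regiodefined enolate, which the sulfinimidoyl chloride dehydrogenates in the same flask (Mukaiyama dehydrogenation: S-attack at C2, syn elimination of the C3 hydrogen); the methyl group ends on the enone β-carbon and C4 is untouched.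

Step 5
Reactants: 10 (S)-3-methyl-4-(3-methylbut-2-en-1-yl)cyclohex-2-en-1-one; 11 prenyl bromide
Product: 13 3-methyl-4,6-bis(3-methylbut-2-en-1-yl)cyclohex-2-en-1-one, via lithium dienolate 12 (not isolated)
Conditions: LDA, THF, −78 °C; then 11, −78 → −20 °C
Reagents that add atoms: none
Why: Kinetic α′-deprotonation of the enone gives the cross-conjugated dienolate, which is alkylated by the allylic bromide (SN2); the new C6 centre is formed as an epimer mixture that is erased in step 14, and the γ-centre C4 is not deprotonated under kinetic conditions.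

Step 6
Reactants: 13 3-methyl-4,6-bis(3-methylbut-2-en-1-yl)cyclohex-2-en-1-one; 14 isobutyraldehyde
Product: 16 2-(1-hydroxy-2-methylpropyl)-3,3-dimethyl-4,6-diprenylcyclohexan-1-one, via magnesium enolate 15 (not isolated)
Conditions: MeMgBr, CuI (20 mol%), THF, −40 → 0 °C; then 14, −78 °C; H2O quench
Reagents that add atoms: methylmagnesium bromide, C[Mg]Br
Why: Copper-catalysed conjugate addition builds the gem-dimethyl carbon and gives the C2 magnesium enolate regiospecifically, which is trapped by aldol addition to isobutyraldehyde; the two new centres (C2 and the carbinol) are removed in steps 7 and 8.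

Step 7
Reactants: 16 2-(1-hydroxy-2-methylpropyl)-3,3-dimethyl-4,6-diprenylcyclohexan-1-one
Product: 17 2-isobutyryl-3,3-dimethyl-4,6-diprenylcyclohexan-1-one
Conditions: Dess–Martin periodinane (1.2 equiv), CH2Cl2, 0 °C → rt
Reagents that add atoms: none
Why: Dess–Martin oxidation of the secondary alcohol to the ketone gives the 2-substituted β-diketone; the hindered tertiary C2–H is not expected to react further with a small excess of reagent.

Step 8
Reactants: 17 2-isobutyryl-3,3-dimethyl-4,6-diprenylcyclohexan-1-one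
Product: 18 2-ethynyl-2-isobutyryl-3,3-dimethyl-4,6-diprenylcyclohexan-1-one (ethynyl trans to the C4 prenyl group)
Conditions: TMS-EBX (1.3 equiv), TBAF (1.3 equiv), THF, −78 °C
Reagents that add atoms: 1-[(trimethylsilyl)ethynyl]-1,2-benziodoxol-3(1H)-one (TMS-EBX), C[Si](C)(C)C#CI1OC(=O)c2ccccc12
Why: Electrophilic α-alkynylation of a 1,3-dicarbonyl compound with an ethynyl-λ3-iodane released by fluoride (addition of the enolate carbon to the alkynyl iodane, α-elimination, 1,2-shift), a mode that tolerates the neighbouring CMe2 because the electrophile is a linear sp carbon; the enolate is attacked axially on the face anti to the axial C3 methyl of the half-chair with equatorial C4 prenyl, which places the ethynyl group trans to that prenyl group and sets the future C1.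

Step 9
Reactants: 18 2-ethynyl-2-isobutyryl-3,3-dimethyl-4,6-diprenylcyclohexan-1-one
Product: 19 2-acetyl-2-isobutyryl-3,3-dimethyl-4,6-diprenylcyclohexan-1-one
Conditions: (SPhos)AuNTf2 (3 mol%), MeOH–H2O (10:1), rt
Reagents that add atoms: water, O
Why: Gold(I)-catalysed Markovnikov hydration of a terminal alkyne gives the methyl ketone; the isolated trisubstituted alkenes and the ketones should not be engaged by the cationic gold catalyst at room temperature.

Step 10
Reactants: 20 2-methylbut-3-yn-2-ol
Product: 21 triethyl[(2-methylbut-3-yn-2-yl)oxy]silane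
Conditions: TESOTf, 2,6-lutidine, CH2Cl2, 0 °C
Reagents that add atoms: triethylsilyl trifluoromethanesulfonate, CC[Si](CC)(CC)OS(=O)(=O)C(F)(F)F
Why: Silylation of a tertiary alcohol with a silyl triflate and a hindered pyridine base.

Step 11
Reactants: 21 triethyl[(2-methylbut-3-yn-2-yl)oxy]silane
Product: 23 4-methyl-4-(triethylsilyloxy)pent-2-ynal, via lithium acetylide 22 (not isolated)
Conditions: n-BuLi, THF, −78 °C; then DMF, −78 → 0 °C; inverse quench into cold aq. KH2PO4
Reagents that add atoms: N,N-dimethylformamide, CN(C)C=O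
Why: Deprotonation of the terminal alkyne and formylation of the acetylide with DMF; the buffered inverse quench releases the ynal from the hemiaminal salt without conjugate addition of dimethylamine.

Step 12
Reactants: 19 2-acetyl-2-isobutyryl-3,3-dimethyl-4,6-diprenylcyclohexan-1-one; 23 4-methyl-4-(triethylsilyloxy)pent-2-ynal
Product: 25 2-[3-hydroxy-6-methyl-6-(triethylsilyloxy)hept-4-ynoyl]-2-isobutyryl-3,3-dimethyl-4,6-diprenylcyclohexan-1-one, via lithium enolate 24 (not isolated)
Conditions: LiHMDS (1.05 equiv), THF, −78 °C; then 23, −78 °C; AcOH, −78 °C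
Reagents that add atoms: none
Why: Directed aldol addition: the acetyl CH3 is the only unhindered α-position (C6–H and the isobutyryl methine are tertiary), so its kinetic lithium enolate forms selectively and adds 1,2 to the ynal; the cold acidic quench keeps the aldolate from transferring an acyl group off the non-enolisable C2, and the carbinol centre is oxidised in step 13.

Step 13
Reactants: 25 2-[3-hydroxy-6-methyl-6-(triethylsilyloxy)hept-4-ynoyl]-2-isobutyryl-3,3-dimethyl-4,6-diprenylcyclohexan-1-one
Product: 27 2-[6-methyl-2,3-dioxo-6-(triethylsilyloxy)hept-4-ynoyl]-2-isobutyryl-3,3-dimethyl-4,6-diprenylcyclohexan-1-one, via β-diketone 26 (not isolated)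
Conditions: Dess–Martin periodinane (4 equiv), pyridine (10 equiv), H2O (1.1 equiv), CH2Cl2, rt; filtration through Celite, no basic aqueous wash
Reagents that add atoms: water, O
Why: Dess–Martin oxidation of the β-hydroxy ketone to the 1,3-diketone, then oxidation of its enol at the central CH2 by further periodinane (the known one-flask conversion of α-unsubstituted β-hydroxy carbonyl compounds into vicinal tricarbonyls), with water delivering the new oxygen through the iodine centre; alkenes, alkyne and silyl ether tolerate the reagent, and the product may be handled as its C3 hydrate.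

Step 14
Reactants: 27 2-[6-methyl-2,3-dioxo-6-(triethylsilyloxy)hept-4-ynoyl]-2-isobutyryl-3,3-dimethyl-4,6-diprenylcyclohexan-1-one
Product: 28 (1R,3S,5S,7R)-3-hydroxy-1-isobutyryl-8,8-dimethyl-5,7-diprenyl-3-[4-methyl-4-(triethylsilyloxy)pent-2-ynoyl]bicyclo[3.2.1]octane-2,9-dione (numbering of the remark; OH endo, acyl exo)
Conditions: Mg(OTf)2 (1.2 equiv), i-Pr2NEt (1.5 equiv), 4 Å MS, CH2Cl2–MeCN (4:1), −20 °C → rt; pH 7 buffer
Reagents that add atoms: none
Why: Mg(II)/amine soft enolisation of the C9 ketone can only go toward C5 (C1 is quaternary, and the alternative isobutyryl enol would hold a methyl group cis to the fully substituted C1 on a tetrasubstituted double bond), and the C5 enol adds to C3, the central and most electrophilic carbonyl of the magnesium-bound tricarbonyl, in an intramolecular aldol addition whose closest known relatives are the additions of enols and enolates to the central carbonyl of vicinal tricarbonyl compounds. The cyclopentane ring C1–C2–C3–C5–C9 closes in the 5-(enolendo)-exo-trig mode, which is acceptable here because the tricarbonyl arm is axial on C1 and so holds C3 directly over the C5 p-lobe of the chair-like enol, letting the bond form along the axial direction that a cyclohexanone enol prefers. C5 is controlled by this tether: the new C3–C5 bond must be cis to the C1–C2 bond, which leaves the C5 prenyl group equatorial and fixes C5 relative to C1 and hence to C7. C3 is controlled by the face of the C3 carbonyl that is attacked: an open arrangement with the C3=O dipole turned away from the C9 oxygen and, under the reversible magnesium-aldolate conditions, the smaller steric demand of the exo position (syn to C9) for the ynoyl group should both put the hydroxyl endo and the acyl group exo. The step needs C3 to be chosen over the ynone carbonyl (six-ring closure) and the alkyne to stay untouched; the first rests on the higher electrophilicity of the central carbonyl and on the relief of the contiguous tricarbonyl array that only C3 attack gives, the second on the non-nucleophilic base and counter-ion.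

Step 15
Reactants: 28 bicyclic α-ketol silyl ether
Product: 29 (1R,3S,5S,7R)-3-hydroxy-3-(4-hydroxy-4-methylpent-2-ynoyl)-1-isobutyryl-8,8-dimethyl-5,7-diprenylbicyclo[3.2.1]octane-2,9-dione
Conditions: HF·pyridine, pyridine, THF, 0 °C
Reagents that add atoms: none
Why: Fluoride cleavage of the tertiary triethylsilyl ether under pyridine-buffered conditions, which should leave the α-ketol and the ynone alone.

Step 16
Reactants: 29 bicyclic diol ynone
Product: 30 target, (1R,3S,5S,7R)-3-hydroxy-3-[(Z)-4-hydroxy-4-methylpent-2-enoyl]-1-isobutyryl-8,8-dimethyl-5,7-diprenylbicyclo[3.2.1]octane-2,9-dione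
Conditions: H2 (1 atm), Lindlar catalyst (Pd/CaCO3, Pb-poisoned), quinoline, EtOAc, 0 °C → rt, stopped after 1 equiv H2
Reagents that add atoms: none
Why: Lindlar semihydrogenation adds H2 syn to the alkyne on the poisoned palladium surface and gives the Z-enone; the trisubstituted prenyl alkenes and the ketones are not reduced, and the neutral last step spares the Z-hydroxy-enone from acid or base.

**Compound list**

1 | 2-methylbut-3-en-2-ol | CC(C)(O)C=C | starting material
2 | ethyl vinyl ether | CCOC=C | starting material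
3 | 2-methylbut-3-en-2-yl vinyl ether | CC(C)(OC=C)C=C | intermediate (not isolated)
4 | 5-methylhex-4-enal | CC(C)=CCCC=O | intermediate
5 | methyl vinyl ketone (but-3-en-2-one) | CC(=O)C=C | starting material
6 | (S)-2-(3-methylbut-2-en-1-yl)-5-oxohexanal | CC(C)=CC[C@@H](C=O)CCC(C)=O | intermediate
7 | 3-hydroxy-4-prenylcyclohexan-1-one (C4 as in 6, carbinol epimers) | CC(C)=CC[C@@H]1CCC(=O)CC1O | intermediate (not isolated)
8 | (S)-4-(3-methylbut-2-en-1-yl)cyclohex-2-en-1-one | CC(C)=CC[C@@H]1CCC(=O)C=C1 | intermediate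
9 | lithium trans-3-methyl-4-prenylcyclohex-1-en-1-olate | CC(C)=CC[C@@H]1CCC(O[Li])=C[C@H]1C | intermediate (not isolated)
10 | (S)-3-methyl-4-(3-methylbut-2-en-1-yl)cyclohex-2-en-1-one | CC(C)=CC[C@@H]1CCC(=O)C=C1C | intermediate
11 | prenyl bromide (1-bromo-3-methylbut-2-ene) | CC(C)=CCBr | starting material
12 | lithium 3-methyl-4-prenylcyclohexa-1,5-dien-1-olate (cross-conjugated dienolate of 10) | CC(C)=CC[C@@H]1CC=C(O[Li])C=C1C | intermediate (not isolated)
13 | 3-methyl-4,6-bis(3-methylbut-2-en-1-yl)cyclohex-2-en-1-one (C4 as in 10, C6 epimers) | CC(C)=CC[C@@H]1CC(CC=C(C)C)C(=O)C=C1C | intermediate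
14 | isobutyraldehyde | CC(C)C=O | starting material
15 | bromomagnesium 3,3-dimethyl-4,6-diprenylcyclohex-1-en-1-olate | CC(C)=CC[C@@H]1CC(CC=C(C)C)C(O[Mg]Br)=CC1(C)C | intermediate (not isolated)
16 | 2-(1-hydroxy-2-methylpropyl)-3,3-dimethyl-4,6-diprenylcyclohexan-1-one (diastereomer mixture at C2, C6 and the carbinol) | CC(C)=CC[C@@H]1CC(CC=C(C)C)C(=O)C(C(O)C(C)C)C1(C)C | intermediate
17 | 2-isobutyryl-3,3-dimethyl-4,6-diprenylcyclohexan-1-one | CC(C)=CC[C@@H]1CC(CC=C(C)C)C(=O)C(C(=O)C(C)C)C1(C)C | intermediate
18 | 2-ethynyl-2-isobutyryl-3,3-dimethyl-4,6-diprenylcyclohexan-1-one (ethynyl trans to C4 prenyl) | CC(C)=CC[C@@H]1CC(CC=C(C)C)C(=O)[C@@](C(=O)C(C)C)(C#C)C1(C)C | intermediate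
19 | 2-acetyl-2-isobutyryl-3,3-dimethyl-4,6-diprenylcyclohexan-1-one (acetyl trans to C4 prenyl) | CC(C)=CC[C@@H]1CC(CC=C(C)C)C(=O)[C@@](C(=O)C(C)C)(C(C)=O)C1(C)C | intermediate
20 | 2-methylbut-3-yn-2-ol | CC(C)(O)C#C | starting material
21 | triethyl[(2-methylbut-3-yn-2-yl)oxy]silane | CC(C)(O[Si](CC)(CC)CC)C#C | intermediate
22 | lithium acetylide of 21 | CC(C)(O[Si](CC)(CC)CC)C#C[Li] | intermediate (not isolated)
23 | 4-methyl-4-(triethylsilyloxy)pent-2-ynal | CC(C)(O[Si](CC)(CC)CC)C#CC=O | intermediate
24 | lithium enolate of the acetyl group of 19 | CC(C)=CC[C@@H]1CC(CC=C(C)C)C(=O)[C@@](C(=O)C(C)C)(C(=C)O[Li])C1(C)C | intermediate (not isolated)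
25 | 2-[3-hydroxy-6-methyl-6-(triethylsilyloxy)hept-4-ynoyl]-2-isobutyryl-3,3-dimethyl-4,6-diprenylcyclohexan-1-one (carbinol epimers) | CC(C)=CC[C@@H]1CC(CC=C(C)C)C(=O)[C@@](C(=O)C(C)C)(C(=O)CC(O)C#CC(C)(C)O[Si](CC)(CC)CC)C1(C)C | intermediate
26 | 2-[6-methyl-3-oxo-6-(triethylsilyloxy)hept-4-ynoyl]-2-isobutyryl-3,3-dimethyl-4,6-diprenylcyclohexan-1-one | CC(C)=CC[C@@H]1CC(CC=C(C)C)C(=O)[C@@](C(=O)C(C)C)(C(=O)CC(=O)C#CC(C)(C)O[Si](CC)(CC)CC)C1(C)C | intermediate (not isolated)
27 | 2-[6-methyl-2,3-dioxo-6-(triethylsilyloxy)hept-4-ynoyl]-2-isobutyryl-3,3-dimethyl-4,6-diprenylcyclohexan-1-one (tricarbonyl precursor of the key step) | CC(C)=CC[C@@H]1CC(CC=C(C)C)C(=O)[C@@](C(=O)C(C)C)(C(=O)C(=O)C(=O)C#CC(C)(C)O[Si](CC)(CC)CC)C1(C)C | intermediate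
28 | (1R,3S,5S,7R)-3-hydroxy-1-isobutyryl-8,8-dimethyl-5,7-diprenyl-3-[4-methyl-4-(triethylsilyloxy)pent-2-ynoyl]bicyclo[3.2.1]octane-2,9-dione (numbering of the remark) | CC(C)=CC[C@@H]1C[C@]2(CC=C(C)C)C(=O)[C@@](C(=O)C(C)C)(C(=O)[C@@]2(O)C(=O)C#CC(C)(C)O[Si](CC)(CC)CC)C1(C)C | intermediate
29 | (1R,3S,5S,7R)-3-hydroxy-3-(4-hydroxy-4-methylpent-2-ynoyl)-1-isobutyryl-8,8-dimethyl-5,7-diprenylbicyclo[3.2.1]octane-2,9-dione | CC(C)=CC[C@@H]1C[C@]2(CC=C(C)C)C(=O)[C@@](C(=O)C(C)C)(C(=O)[C@@]2(O)C(=O)C#CC(C)(C)O)C1(C)C | intermediate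
30 | CNP0190794.1, (1R,3S,5S,7R)-3-hydroxy-3-[(Z)-4-hydroxy-4-methylpent-2-enoyl]-1-isobutyryl-8,8-dimethyl-5,7-diprenylbicyclo[3.2.1]octane-2,9-dione | CC(C)=CC[C@@H]1C[C@]2(CC=C(C)C)C(=O)[C@@](C(=O)C(C)C)(C(=O)[C@@]2(O)C(=O)/C=C\C(C)(C)O)C1(C)C | target

**Step count**

Total: 16 steps. Longest linear sequence: 14 steps (steps 1–9 and 12–16); steps 10–11 form the side-chain branch that joins at step 12.

**Steps most likely to fail**

Step 14 (key aldol). The newly formed C3 alkoxide, or the amine, may add to the ynone terminus (5-endo-dig closure to a furanone), or the C5 enol may close onto the ynone carbonyl instead of C3. In that case the alkyne would be reduced before the ring is closed. Setting out from 25, Lindlar semihydrogenation (H2, Pd/CaCO3–Pb, quinoline, EtOAc) should give the (Z)-allylic alcohol 2-[(Z)-3-hydroxy-6-methyl-6-(triethylsilyloxy)hept-4-enoyl]-2-isobutyryl-3,3-dimethyl-4,6-diprenylcyclohexan-1-one F1. Dess–Martin periodinane/pyridine/H2O as in step 13 would turn it into the (Z)-enone tricarbonyl 2-[(Z)-6-methyl-2,3-dioxo-6-(triethylsilyloxy)hept-4-enoyl]-2-isobutyryl-3,3-dimethyl-4,6-diprenylcyclohexan-1-one F2. The same Mg(OTf)2/i-Pr2NEt aldol would close it to the bicyclic (Z)-enone silyl ether F3, in which attack of the C3 oxygen on the enone would be a geometrically disfavoured 5-endo-trig process. HF·pyridine would then give 30 directly, so the fallback rejoins the route at 30.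

Step 9 (alkyne hydration). A carbonyl oxygen on the quaternary carbon may take part (5-endo attack at the alkyne terminus, leading to the anti-Markovnikov aldehyde), or the gold-activated alkyne may cyclise onto a prenyl alkene. Hydration would then be replaced by hydrometalation–oxidation. From 18, ruthenium-catalysed Markovnikov hydrosilylation ([Cp*Ru(MeCN)3]PF6, (EtO)3SiH, CH2Cl2, 0 °C → rt) should give the α-silyl alkene 2-isobutyryl-3,3-dimethyl-4,6-diprenyl-2-[1-(triethoxysilyl)vinyl]cyclohexan-1-one F4. Tamao–Fleming oxidation (KF, KHCO3, H2O2, THF–MeOH, 0 °C) would deliver 19, where the route is rejoined.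

Step 13 (one-flask oxidation to the tricarbonyl). The periodinane may stop at the 1,3-diketone or transfer acetate instead of oxygen to the central carbon. The oxygen would then be introduced in separate, defined events. From 25, Dess–Martin periodinane (1.2 equiv, CH2Cl2) gives 26, which is now isolated. Regitz diazo transfer (p-acetamidobenzenesulfonyl azide, Et3N, MeCN, 0 °C) gives the 2-diazo-1,3-diketone 2-[2-diazo-6-methyl-3-oxo-6-(triethylsilyloxy)hept-4-ynoyl]-2-isobutyryl-3,3-dimethyl-4,6-diprenylcyclohexan-1-one F5. Rh2(OAc)4-catalysed O–H insertion into water (wet CH2Cl2, rt) gives the 2-hydroxy-1,3-diketone 2-[2-hydroxy-6-methyl-3-oxo-6-(triethylsilyloxy)hept-4-ynoyl]-2-isobutyryl-3,3-dimethyl-4,6-diprenylcyclohexan-1-one F6. Dess–Martin oxidation of that alcohol returns to 27.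

**Further compounds**

F1 | step 14 | 2-[(Z)-3-hydroxy-6-methyl-6-(triethylsilyloxy)hept-4-enoyl]-2-isobutyryl-3,3-dimethyl-4,6-diprenylcyclohexan-1-one | CC(C)=CC[C@@H]1CC(CC=C(C)C)C(=O)[C@@](C(=O)C(C)C)(C(=O)CC(O)/C=C\C(C)(C)O[Si](CC)(CC)CC)C1(C)C
F2 | step 14 | 2-[(Z)-6-methyl-2,3-dioxo-6-(triethylsilyloxy)hept-4-enoyl]-2-isobutyryl-3,3-dimethyl-4,6-diprenylcyclohexan-1-one | CC(C)=CC[C@@H]1CC(CC=C(C)C)C(=O)[C@@](C(=O)C(C)C)(C(=O)C(=O)C(=O)/C=C\C(C)(C)O[Si](CC)(CC)CC)C1(C)C
F3 | step 14 | (1R,3S,5S,7R)-3-hydroxy-1-isobutyryl-8,8-dimethyl-5,7-diprenyl-3-[(Z)-4-methyl-4-(triethylsilyloxy)pent-2-enoyl]bicyclo[3.2.1]octane-2,9-dione | CC(C)=CC[C@@H]1C[C@]2(CC=C(C)C)C(=O)[C@@](C(=O)C(C)C)(C(=O)[C@@]2(O)C(=O)/C=C\C(C)(C)O[Si](CC)(CC)CC)C1(C)C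
F4 | step 9 | 2-isobutyryl-3,3-dimethyl-4,6-diprenyl-2-[1-(triethoxysilyl)vinyl]cyclohexan-1-one | CC(C)=CC[C@@H]1CC(CC=C(C)C)C(=O)[C@@](C(=O)C(C)C)(C(=C)[Si](OCC)(OCC)OCC)C1(C)C
F5 | step 13 | 2-[2-diazo-6-methyl-3-oxo-6-(triethylsilyloxy)hept-4-ynoyl]-2-isobutyryl-3,3-dimethyl-4,6-diprenylcyclohexan-1-one | CC(C)=CC[C@@H]1CC(CC=C(C)C)C(=O)[C@@](C(=O)C(C)C)(C(=O)C(=[N+]=[N-])C(=O)C#CC(C)(C)O[Si](CC)(CC)CC)C1(C)C
F6 | step 13 | 2-[2-hydroxy-6-methyl-3-oxo-6-(triethylsilyloxy)hept-4-ynoyl]-2-isobutyryl-3,3-dimethyl-4,6-diprenylcyclohexan-1-one | CC(C)=CC[C@@H]1CC(CC=C(C)C)C(=O)[C@@](C(=O)C(C)C)(C(=O)C(O)C(=O)C#CC(C)(C)O[Si](CC)(CC)CC)C1(C)C
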